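**Strategy.** Everything rests on disconnecting, as an aldol, the bond between the quaternary methyl-bearing carbon (C1) and the neighbouring acetoxy carbon of the ten-membered ring (C2). With the cyclohexene acetoxy carbon C14, these atoms form a 1,3-dioxygenated array. Before the cyclohexene exists, C14 is an α-branched aldehyde whose only α-hydrogen sits on C1, and C2 is an ynal (C3≡C4, the later Z-alkene). Soft enolisation and intramolecular Mukaiyama aldol addition close the ten-membered carbocycle and create quaternary C1 and carbinol C2 in one operation. The precursor is an open-chain dialdehyde built on a malic-acid-derived lactone; allylation at C14 and ring-closing metathesis add the six-membered ring afterwards.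

Key step: step 17

Remark on labels: C1 = quaternary C(CH3); C2(OAc)–C3=C4–C5(C16H2OH)=C6–C7(O-lactone)–C8(OH)–C9(OAc)–C10 complete the ten-membered ring; C10–C11(CH3)=C12–C13–C14(OAc)–C1 is the cyclohexene; C17(CH3) and C19(=O) are the lactone α-carbon and carbonyl.
Remark on the chemistry: 1, 4, 7, 15 and 23 are taken as commercial; the C1 configuration written for 26 and 27 is the one expected from a chair Claisen transition state and is erased in step 17.

Step 1
Reactants: 1 allyl propargyl ether
Product: 3 (1E)-1-iodo-2-methyl-3-(allyloxy)prop-1-ene, via alkenylalane 2 (not isolated)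
Conditions: Me3Al, Cp2ZrCl2 (cat.), CH2Cl2, 0 °C to rt; then I2, THF, −30 °C
Reagents that add atoms: trimethylaluminium C[Al](C)C; iodine II
Why: Negishi zirconium-catalysed carboalumination adds CH3–Al syn across the terminal alkyne (methyl to the internal carbon) and iodinolysis goes with retention, so iodine ends cis to the methyl group.

Step 2
Reactants: 4 dimethyl (S)-malate
Product: 5 dimethyl (2S,3R)-2-hydroxy-3-methylbutanedioate
Conditions: LDA (2.2 equiv), THF, −78 to −20 °C; MeI, −78 °C; AcOH
Reagents that add atoms: iodomethane CI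
Why: Fráter–Seebach alkylation: the chelated alkoxide–enolate dianion is methylated anti to the carbinol oxygen, which sets C17 next to the chiral-pool centre C8.

Step 3
Reactants: 5 dimethyl (2S,3R)-2-hydroxy-3-methylbutanedioate
Product: 6 (2S,3R)-2-hydroxy-3-methylbutanedioic acid
Conditions: LiOH, THF/H2O, 0 °C to rt; then HCl (aq)
Reagents that add atoms: lithium hydroxide [Li+].[OH-]
Why: Saponification of both methyl esters; the carboxylate salts should not epimerise under these mild conditions.

Step 4
Reactants: 6 (2S,3R)-2-hydroxy-3-methylbutanedioic acid; 7 pivalaldehyde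
Product: 8 (2R)-2-[(2S,4S)-2-tert-butyl-5-oxo-1,3-dioxolan-4-yl]propanoic acid
Conditions: TsOH (cat.), H2SO4 (cat.), pentane, reflux, water separator; crystallisation
Reagents that add atoms: none
Why: Acid-catalysed acetalisation of the α-hydroxy acid unit gives the 1,3-dioxolan-4-one, whose cis isomer (tert-butyl cis to the side chain) is favoured and crystallised; it stores the C8 configuration for self-regeneration of the stereocentre.

Step 5
Reactants: 8 dioxolanone acid
Product: 9 tert-butyl (2R)-2-[(2S,4S)-2-tert-butyl-5-oxo-1,3-dioxolan-4-yl]propanoate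
Conditions: isobutene, H2SO4 (cat.), CH2Cl2, sealed vessel, rt
Reagents that add atoms: 2-methylpropene CC(C)=C
Why: Acid-catalysed addition of the acid to isobutene gives a tert-butyl ester that resists alkoxides and organolithiums and cannot lactonise with the later C9 hydroxyl.

Step 6
Reactants: 9 tert-butyl ester
Product: 11 tert-butyl (2R)-2-[(2S,4R)-2-tert-butyl-4-(hydroxymethyl)-5-oxo-1,3-dioxolan-4-yl]propanoate, via lithium enolate 10 (not isolated)
Conditions: LiN(SiMe3)2, THF, −78 °C; CH2O (gas), −78 °C; AcOH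
Reagents that add atoms: formaldehyde C=O
Why: Aldol addition under self-regeneration of the stereocentre: the more acidic dioxolanone C–H is removed selectively and the planar enolate takes formaldehyde anti to the tert-butyl group, so C9 replaces H at C8 with retention.

Step 7
Reactants: 11 hydroxymethyl dioxolanone
Product: 12 tert-butyl (2R)-2-[(2S,4R)-2-tert-butyl-4-formyl-5-oxo-1,3-dioxolan-4-yl]propanoate
Conditions: Dess–Martin periodinane, CH2Cl2, rt
Reagents that add atoms: none
Why: Dess–Martin oxidation of the neopentyl primary alcohol gives a non-enolisable aldehyde without touching the acetal or the esters.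

Step 8
Reactants: 12 formyl dioxolanone; 3 (E)-alkenyl iodide
Product: 14 tert-butyl (2R)-2-[(2S,4R)-2-tert-butyl-4-[(1S,2E)-1-hydroxy-3-methyl-4-(allyloxy)but-2-en-1-yl]-5-oxo-1,3-dioxolan-4-yl]propanoate, via alkenylchromium 13 (not isolated)
Conditions: CrCl2 (4 equiv), NiCl2 (cat.), DMF, rt
Reagents that add atoms: none
Why: Nozaki–Hiyama–Kishi coupling adds the alkenylchromium reagent chemoselectively to the aldehyde with retention of alkene geometry, and polar Felkin–Anh control (C8–O anti to the nucleophile, approach past the flat ring carbonyl and not past branched C17) should set 9S, with C8–O and C9–O syn along C7–C10.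

Step 9
Reactants: 14 allylic alcohol; 15 tert-butyl(diphenyl)(prop-2-yn-1-yloxy)silane
Product: 17 ynone (C7 ketone, C6≡C5, C16 silyl ether, free C8 and C9 hydroxyls, tert-butyl ester), via lithium acetylide 16 (not isolated)
Conditions: 15, n-BuLi, THF, −78 °C; 14, LiN(SiMe3)2, THF, −78 °C, then the acetylide, −78 °C; AcOH
Reagents that add atoms: none
Why: Acyl substitution at the activated dioxolanone carbonyl: the acetylide adduct is stable at −78 °C and collapses on quench to the ynone, releasing pivalaldehyde and the tertiary C8 hydroxyl, while the tert-butyl ester is inert.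

Step 10
Reactants: 17 ynone
Product: 18 (Z)-β-iodoenone (iodine on C5, cis to the C7 carbonyl)
Conditions: NaI, AcOH, MeCN, rt
Reagents that add atoms: sodium iodide [Na+].[I-]
Why: Conjugate hydroiodination of the ynone (iodide to C5, anti protonation at C6) gives the Z isomer, which is the geometry needed for the C5=C6 bond of the ring.

Step 11
Reactants: 18 (Z)-β-iodoenone
Product: 19 C9 acetate with free (7S)-hydroxyl (7,9-anti)
Conditions: SmI2 (30 mol %), CH3CHO, THF, −10 °C
Reagents that add atoms: acetaldehyde CC=O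
Why: Evans–Tishchenko reduction: the samarium-bound hemiacetal of the C9 hydroxyl and acetaldehyde delivers hydride to C7 through a six-membered chair, which sets C7 anti to C9, leaves C9 as its acetate and frees the C7 hydroxyl.

Step 12
Reactants: 19 hydroxy tert-butyl ester
Product: 21 iodo lactone (C7–O–C19 γ-lactone, free C8–OH), via hydroxy acid 20 (not isolated)
Conditions: CF3CO2H, CH2Cl2, 0 °C to rt
Reagents that add atoms: none
Why: Acidolysis of the tert-butyl ester and lactonisation with the only free secondary alcohol (C7–OH, since C9 is acetylated) fix the lactone regiochemistry.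

Step 13
Reactants: 21 iodo lactone
Product: 22 C8 triethylsilyl ether of 21
Conditions: Et3SiOTf, 2,6-lutidine, CH2Cl2, 0 °C
Reagents that add atoms: triethylsilyl trifluoromethanesulfonate CC[Si](CC)(CC)OS(=O)(=O)C(F)(F)F
Why: Silylation of the tertiary alcohol with the silyl triflate prevents hemiacetal formation with the C14 aldehyde made in step 15.

Step 14
Reactants: 22 silylated iodo lactone; 23 propargyl alcohol
Product: 24 enyne alcohol (C2H2OH–C3≡C4–C5=C6, C4 cis to C7)
Conditions: PdCl2(PPh3)2 (5 mol %), CuI (10 mol %), Et3N, THF, rt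
Reagents that add atoms: none
Why: Sonogashira coupling of the (Z)-alkenyl iodide goes with retention of geometry; insertion into the C–I bond should be faster than ionisation of the hindered allylic lactone.

Step 15
Reactants: 24 enyne alcohol
Product: 26 aldehyde (C14HO–C1H(CH3)–C10H(isopropenyl)), via propenyl ether 25 (not isolated)
Conditions: [IrCl(C8H14)2]2 (1 mol %), PCy3, NaBPh4, CH2Cl2/acetone, rt; then PPh3, ClCH2CH2Cl, 80 °C
Reagents that add atoms: none
Why: Iridium-catalysed olefin isomerisation–Claisen rearrangement: the unhindered O-allyl group becomes the (E)-propenyl ether, whose chair [3,3] shift forms C10–C1 and the isopropenyl group; allylic strain with the C11 methyl holds H9 in the alkene plane, so C1 adds to C10 anti to bulky C8, which gives the target configuration at C10.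

Step 16
Reactants: 26 hydroxy aldehyde
Product: 27 dialdehyde (C14 aldehyde and C2 ynal)
Conditions: Dess–Martin periodinane, pyridine, CH2Cl2, 0 °C
Reagents that add atoms: none
Why: Dess–Martin oxidation of the primary propargylic alcohol gives the ynal; the existing aldehyde, the silyl ethers and the acetate are inert.

Step 17
Reactants: 27 dialdehyde
Product: 30 ten-membered β-hydroxy aldehyde (C1 quaternary, (2S)-C2–OH, ring alkyne C3≡C4), via enol silane 28 (not isolated), via silyl aldolate 29 (not isolated)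
Conditions: Me3SiOTf (3 equiv), i-Pr2NEt (4 equiv), CH2Cl2, 0.002 M (slow addition of 27), −78 to −20 °C; then citric acid (aq), THF
Reagents that add atoms: none
Why: Me3SiOTf/i-Pr2NEt silylates the only enolisable carbonyl, the C14 aldehyde, to enol silane 28 (C1 is its sole α-carbon; the ynal has no α-hydrogen and acetate and lactone are not enolised at low temperature), then the silyl triflate activates the ynal and C1 attacks C2 in an open Mukaiyama aldol transition state with silyl transfer to the new alkoxide (29), which the acidic work-up desilylates. The closest known reaction types are the one-pot silyl triflate/amine Mukaiyama aldol addition and Lewis-acid-mediated Mukaiyama aldol macrocyclisations. The ten-membered ring closes in a 10-exo-trig mode at the aldehyde carbon, with the enol double bond exocyclic to the forming ring. At C1, H10 lies in the enol plane (allylic strain) and the tether through C9 can deliver C2 only to the enol face syn to C9 and anti to the isopropenyl group, which is the target configuration. At C2, the ynal face is left to the ring-forming transition state, which is expected to give 2S, and this is the less secure element. The step needs ring closure to beat intermolecular aldol addition, which high dilution and the rigid cis-enyne and lactone (holding the two aldehydes close) should secure.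

Step 18
Reactants: 30 β-hydroxy aldehyde
Product: 32 homoallylic alcohol ((14S)-C14–OH bearing the allyl group, 2,14-anti diol), via borate ester 31 (not isolated)
Conditions: diisopropyl (R,R)-tartrate allylboronate, 4 Å molecular sieves, toluene, −78 °C to rt; NaHCO3 (aq)
Reagents that add atoms: diisopropyl (4R,5R)-2-allyl-1,3,2-dioxaborolane-4,5-dicarboxylate C=CCB1O[C@@H](C(=O)OC(C)C)[C@H](C(=O)OC(C)C)O1
Why: Tartrate-ester allylboration (Roush allylation): the (R,R)-boronate adds through a chair transition state to the Si face of the hindered aldehyde under reagent control, which gives 14S; lactone and acetate do not react with the boronate.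

Step 19
Reactants: 32 homoallylic alcohol
Product: 33 bicyclic enyne diol (cyclohexene C11=C12 closed)
Conditions: second-generation Grubbs catalyst RuCl2(=CHPh)(H2IMes)(PCy3) (5 mol %), CH2Cl2, 0.005 M, 40 °C
Reagents that add atoms: none
Why: Ring-closing metathesis between the allyl and isopropenyl groups closes the six-membered ring as the trisubstituted alkene with loss of ethene, and six-ring closure should outpace reaction at the hindered ring alkyne.

Step 20
Reactants: 33 bicyclic enyne diol
Product: 34 Z,Z-diene diol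
Conditions: H2 (1 atm), Lindlar catalyst (Pd on CaCO3 poisoned with Pb(OAc)2), quinoline, EtOAc, rt
Reagents that add atoms: none
Why: Lindlar semihydrogenation adds H2 syn to the ring alkyne only, which gives the cis C3=C4 bond; the remaining alkenes are trisubstituted and inert.

Step 21
Reactants: 34 diene diol
Product: 35 2,9,14-triacetate (C8 and C16 still silylated)
Conditions: Ac2O, pyridine, DMAP (cat.), CH2Cl2, rt
Reagents that add atoms: acetic anhydride CC(=O)OC(C)=O
Why: Acetylation of the two free secondary alcohols (C2 and C14); the tertiary C8 oxygen and C16 are protected as silyl ethers.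

Step 22
Reactants: 35 triacetate
Product: 36 target CNP0215504.2
Conditions: HF·pyridine, pyridine, THF, 0 °C to rt
Reagents that add atoms: none
Why: Fluoride cleavage of both silyl ethers under acidic, non-basic conditions should leave the three acetates and the lactone intact and avoid acetyl migration.

**Compound list**

1 | 3-(prop-2-yn-1-yloxy)prop-1-ene (allyl propargyl ether) | C=CCOCC#C | starting material
2 | dimethyl[(1E)-2-methyl-3-(allyloxy)prop-1-en-1-yl]aluminium | C[Al](C)/C=C(\C)COCC=C | intermediate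
3 | (1E)-1-iodo-2-methyl-3-(allyloxy)prop-1-ene | I/C=C(\C)COCC=C | intermediate
4 | dimethyl (2S)-2-hydroxybutanedioate | COC(=O)C[C@H](O)C(=O)OC | starting material
5 | dimethyl (2S,3R)-2-hydroxy-3-methylbutanedioate | COC(=O)[C@H](C)[C@H](O)C(=O)OC | intermediate
6 | (2S,3R)-2-hydroxy-3-methylbutanedioic acid | OC(=O)[C@H](C)[C@H](O)C(=O)O | intermediate
7 | 2,2-dimethylpropanal | CC(C)(C)C=O | starting material
8 | (2R)-2-[(2S,4S)-2-tert-butyl-5-oxo-1,3-dioxolan-4-yl]propanoic acid | OC(=O)[C@H](C)[C@@H]1O[C@H](C(C)(C)C)OC1=O | intermediate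
9 | tert-butyl (2R)-2-[(2S,4S)-2-tert-butyl-5-oxo-1,3-dioxolan-4-yl]propanoate | CC(C)(C)OC(=O)[C@H](C)[C@@H]1O[C@H](C(C)(C)C)OC1=O | intermediate
10 | lithium enolate of 9 (dioxolanone C4=C5–OLi) | CC(C)(C)OC(=O)[C@H](C)C1=C(O[Li])O[C@@H](C(C)(C)C)O1 | intermediate
11 | tert-butyl (2R)-2-[(2S,4R)-2-tert-butyl-4-(hydroxymethyl)-5-oxo-1,3-dioxolan-4-yl]propanoate | CC(C)(C)OC(=O)[C@H](C)[C@@]1(O[C@H](C(C)(C)C)OC1=O)CO | intermediate
12 | tert-butyl (2R)-2-[(2S,4R)-2-tert-butyl-4-formyl-5-oxo-1,3-dioxolan-4-yl]propanoate | CC(C)(C)OC(=O)[C@H](C)[C@@]1(O[C@H](C(C)(C)C)OC1=O)C=O | intermediate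
13 | dichloro[(1E)-2-methyl-3-(allyloxy)prop-1-en-1-yl]chromium | Cl[Cr](Cl)/C=C(\C)COCC=C | intermediate
14 | tert-butyl (2R)-2-[(2S,4R)-2-tert-butyl-4-[(1S,2E)-1-hydroxy-3-methyl-4-(allyloxy)but-2-en-1-yl]-5-oxo-1,3-dioxolan-4-yl]propanoate | CC(C)(C)OC(=O)[C@H](C)[C@@]1(O[C@H](C(C)(C)C)OC1=O)[C@@H](O)/C=C(\C)COCC=C | intermediate
15 | tert-butyl(diphenyl)(prop-2-yn-1-yloxy)silane | C#CCO[Si](c1ccccc1)(c1ccccc1)C(C)(C)C | starting material
16 | lithium acetylide of 15 | [Li]C#CCO[Si](c1ccccc1)(c1ccccc1)C(C)(C)C | intermediate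
17 | ynone: tert-butyl ester (C19), C17 methyl, C8 tertiary OH bearing the C7(=O)–C≡C–CH2OTBDPS ynone and the (9S)-CH(OH)–(E)-CH=C(CH3)CH2O-allyl arm | CC(C)(C)OC(=O)[C@H](C)[C@](O)(C(=O)C#CCO[Si](c1ccccc1)(c1ccccc1)C(C)(C)C)[C@@H](O)/C=C(\C)COCC=C | intermediate
18 | (Z)-β-iodoenone from 17 (I on C5, cis to C7=O) | CC(C)(C)OC(=O)[C@H](C)[C@](O)(C(=O)/C=C(\I)CO[Si](c1ccccc1)(c1ccccc1)C(C)(C)C)[C@@H](O)/C=C(\C)COCC=C | intermediate
19 | (7S)-alcohol, C9 acetate (7,9-anti; 8,9-syn), tert-butyl ester | CC(C)(C)OC(=O)[C@H](C)[C@](O)([C@@H](O)/C=C(\I)CO[Si](c1ccccc1)(c1ccccc1)C(C)(C)C)[C@@H](OC(C)=O)/C=C(\C)COCC=C | intermediate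
20 | free carboxylic acid of 19 | OC(=O)[C@H](C)[C@](O)([C@@H](O)/C=C(\I)CO[Si](c1ccccc1)(c1ccccc1)C(C)(C)C)[C@@H](OC(C)=O)/C=C(\C)COCC=C | intermediate
21 | iodo lactone: γ-lactone C7–O–C19 with C6, 8-OH and 17-CH3 cis on the ring, (Z)-iodoalkene on C7, C9 acetate | I/C(CO[Si](c1ccccc1)(c1ccccc1)C(C)(C)C)=C\[C@@H]1OC(=O)[C@H](C)[C@@]1(O)[C@@H](OC(C)=O)/C=C(\C)COCC=C | intermediate
22 | C8 triethylsilyl ether of 21 | I/C(CO[Si](c1ccccc1)(c1ccccc1)C(C)(C)C)=C\[C@@H]1OC(=O)[C@H](C)[C@@]1(O[Si](CC)(CC)CC)[C@@H](OC(C)=O)/C=C(\C)COCC=C | intermediate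
23 | prop-2-yn-1-ol | C#CCO | starting material
24 | enyne alcohol: 22 with I replaced by C≡C–CH2OH | OCC#C/C(CO[Si](c1ccccc1)(c1ccccc1)C(C)(C)C)=C\[C@@H]1OC(=O)[C@H](C)[C@@]1(O[Si](CC)(CC)CC)[C@@H](OC(C)=O)/C=C(\C)COCC=C | intermediate
25 | (E)-prop-1-enyl ether isomer of 24 | OCC#C/C(CO[Si](c1ccccc1)(c1ccccc1)C(C)(C)C)=C\[C@@H]1OC(=O)[C@H](C)[C@@]1(O[Si](CC)(CC)CC)[C@@H](OC(C)=O)/C=C(\C)CO/C=C/C | intermediate
26 | Claisen aldehyde: C10 bearing isopropenyl and the C1H(CH3)–C14HO unit (C1/C10 syn), C2H2OH on the alkyne | OCC#C/C(CO[Si](c1ccccc1)(c1ccccc1)C(C)(C)C)=C\[C@@H]1OC(=O)[C@H](C)[C@@]1(O[Si](CC)(CC)CC)[C@@H](OC(C)=O)[C@@H](C(C)=C)[C@@H](C)C=O | intermediate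
27 | dialdehyde: 26 with the C2 ynal | O=CC#C/C(CO[Si](c1ccccc1)(c1ccccc1)C(C)(C)C)=C\[C@@H]1OC(=O)[C@H](C)[C@@]1(O[Si](CC)(CC)CC)[C@@H](OC(C)=O)[C@@H](C(C)=C)[C@@H](C)C=O | intermediate
28 | (E)-trimethylsilyl enol ether of the C14 aldehyde of 27 | O=CC#C/C(CO[Si](c1ccccc1)(c1ccccc1)C(C)(C)C)=C\[C@@H]1OC(=O)[C@H](C)[C@@]1(O[Si](CC)(CC)CC)[C@@H](OC(C)=O)[C@@H](C(C)=C)/C(C)=C/O[Si](C)(C)C | intermediate
29 | C2 trimethylsilyl ether of 30 | C[Si](C)(C)O[C@H]1C#C/C(CO[Si](c2ccccc2)(c2ccccc2)C(C)(C)C)=C\[C@@H]2OC(=O)[C@H](C)[C@@]2(O[Si](CC)(CC)CC)[C@@H](OC(C)=O)[C@@H](C(C)=C)[C@]1(C)C=O | intermediate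
30 | ten-membered cycloenyne: quaternary C1 (CH3, CHO), (2S)-OH, C9 acetate, C10 isopropenyl, fused lactone | O[C@H]1C#C/C(CO[Si](c2ccccc2)(c2ccccc2)C(C)(C)C)=C\[C@@H]2OC(=O)[C@H](C)[C@@]2(O[Si](CC)(CC)CC)[C@@H](OC(C)=O)[C@@H](C(C)=C)[C@]1(C)C=O | intermediate
31 | tartrate borate ester of 32 at O14 | O[C@H]1C#C/C(CO[Si](c2ccccc2)(c2ccccc2)C(C)(C)C)=C\[C@@H]2OC(=O)[C@H](C)[C@@]2(O[Si](CC)(CC)CC)[C@@H](OC(C)=O)[C@@H](C(C)=C)[C@]1(C)[C@@H](OB2O[C@@H](C(=O)OC(C)C)[C@H](C(=O)OC(C)C)O2)CC=C | intermediate
32 | homoallylic alcohol: 30 with C14 as (14S)-CH(OH)–CH2CH=CH2 | O[C@H]1C#C/C(CO[Si](c2ccccc2)(c2ccccc2)C(C)(C)C)=C\[C@@H]2OC(=O)[C@H](C)[C@@]2(O[Si](CC)(CC)CC)[C@@H](OC(C)=O)[C@@H](C(C)=C)[C@]1(C)[C@@H](O)CC=C | intermediate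
33 | trans-fused bicyclic enyne 2,14-diol (cyclohexene closed) | O[C@H]1C#C/C(CO[Si](c2ccccc2)(c2ccccc2)C(C)(C)C)=C\[C@@H]2OC(=O)[C@H](C)[C@@]2(O[Si](CC)(CC)CC)[C@@H](OC(C)=O)[C@H]2C(C)=CC[C@H](O)[C@]12C | intermediate
34 | Z,Z-diene 2,14-diol | O[C@H]1/C=C\C(CO[Si](c2ccccc2)(c2ccccc2)C(C)(C)C)=C/[C@@H]2OC(=O)[C@H](C)[C@@]2(O[Si](CC)(CC)CC)[C@@H](OC(C)=O)[C@H]2C(C)=CC[C@H](O)[C@]12C | intermediate
35 | 2,9,14-triacetate, 8-O-triethylsilyl, 16-O-tert-butyldiphenylsilyl | CC(=O)O[C@H]1/C=C\C(CO[Si](c2ccccc2)(c2ccccc2)C(C)(C)C)=C/[C@@H]2OC(=O)[C@H](C)[C@@]2(O[Si](CC)(CC)CC)[C@@H](OC(C)=O)[C@H]2C(C)=CC[C@H](OC(C)=O)[C@]12C | intermediate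
36 | CNP0215504.2 (1R,2S,7S,8S,9S,10S,14S,17R; 3Z,5E) | CC(=O)O[C@H]1/C=C\C(CO)=C/[C@@H]2OC(=O)[C@H](C)[C@@]2(O)[C@@H](OC(C)=O)[C@H]2C(C)=CC[C@H](OC(C)=O)[C@]12C | target

**Count and risks**

Total step count: 22. Longest linear sequence: 21 steps (steps 2 to 22, from 4); step 1 is a one-step side branch.

Step 17 is the most exposed. The open aldol transition state may show poor facial selectivity at the ynal carbon C2, and intermolecular aldol addition may compete with ring closure. The fallback corrects C2 once both carbocycles exist: C2-epimeric material is taken through steps 18 and 19, and the fallback sets out from 33. MnO2 in CH2Cl2 oxidises the propargylic alcohol selectively (the homoallylic C14–OH is untouched) to the ring ynone F1. Transfer hydrogenation of F1 with RuCl(p-cymene)[(R,R)-TsDPEN] in HCO2H/Et3N, with the alkyne as the directing π-group and the catalyst in control, comes back to 33 with the 2S configuration.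

Step 15 is next. The iridium catalyst may be inhibited by the enyne and the free propargylic alcohol, or the allyl ether may isomerise without clean rearrangement at hindered C10. The fallback runs the sigmatropic step before any alkyne is present and sets out from 22: the same isomerisation gives the propenyl ether F2, which on heating rearranges to the iodo aldehyde F3. Sonogashira coupling of F3 with 23 under the conditions of step 14 comes back to the route at 26.

Step 19 is third. Enyne metathesis at the strained ring alkyne, or binding of the ruthenium carbene to it, may outrun six-ring closure. The fallback removes the alkyne first and sets out from 32: Lindlar semihydrogenation with monitored hydrogen uptake gives the triene diol F4, and ring-closing metathesis of F4 with the same ruthenium catalyst comes back to the route at 34.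

Further compounds
F1 | step 17 | ring ynone (C2 ketone) derived from 33 | O=C1C#C/C(CO[Si](c2ccccc2)(c2ccccc2)C(C)(C)C)=C\[C@@H]2OC(=O)[C@H](C)[C@@]2(O[Si](CC)(CC)CC)[C@@H](OC(C)=O)[C@H]2C(C)=CC[C@H](O)[C@]12C
F2 | step 15 | (E)-prop-1-enyl ether isomer of 22 | I/C(CO[Si](c1ccccc1)(c1ccccc1)C(C)(C)C)=C\[C@@H]1OC(=O)[C@H](C)[C@@]1(O[Si](CC)(CC)CC)[C@@H](OC(C)=O)/C=C(\C)CO/C=C/C
F3 | step 15 | iodo aldehyde (Claisen product of F2) | I/C(CO[Si](c1ccccc1)(c1ccccc1)C(C)(C)C)=C\[C@@H]1OC(=O)[C@H](C)[C@@]1(O[Si](CC)(CC)CC)[C@@H](OC(C)=O)[C@@H](C(C)=C)[C@@H](C)C=O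
F4 | step 19 | triene diol (Z-alkene in place of the ring alkyne of 32) | O[C@H]1/C=C\C(CO[Si](c2ccccc2)(c2ccccc2)C(C)(C)C)=C/[C@@H]2OC(=O)[C@H](C)[C@@]2(O[Si](CC)(CC)CC)[C@@H](OC(C)=O)[C@@H](C(C)=C)[C@]1(C)[C@@H](O)CC=C
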